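Which charge of second substrate leaves the most target after 3.0 min, and how fast does the amount fall beyond that charge?

common to all: starting material 0.020 M; free enzyme 0.019 mol%

|  | second substrate | remark | time |
|---|---|---|---|
| dusk | 0.55 equiv | run made earlier |  |
| dawn | 3.1 equiv | run made earlier |  |
| ochre | 0.400 equiv |  | 3.0 min |
| red | 0.600 equiv |  | 3.0 min |
| blue | 1.00 equiv |  | 3.0 min |
| green | 1.50 equiv |  | 3.0 min |
| violet | 2.50 equiv |  | 3.0 min |

| run | time / s | target / % |
|---|---|---|
| dusk | 10.0 | 3.4 |
| dusk | 12.0 | 3.6 |
| dusk | 20.0 | 7.0 |
| dusk | 30.0 | 11.2 |
| dusk | 50.0 | 17.2 |
| dusk | 90.0 | 24.5 |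
| dawn | 10.0 | 4.9 |
| dawn | 12.0 | 2.9 |
| dawn | 20.0 | 6.2 |
| dawn | 30.0 | 8.3 |
| dawn | 50.0 | 7.4 |
| dawn | 90.0 | 9.6 |

(readings scatter by 1 percentage point)

- amount of target at the end, in percent of the starting material charged for ochre, red, blue, green, violet, in this order
- the shape of the row from first to last (falls all the way / rises all the way / hardly changes / rises, then falls / falls, then rises)

- "hardly changes" means that all values lie within two and a half points (for a concentration: within two and a half percent of the largest)

Two amounts answer this for me. The first is what the charge allows: each target takes up one second substrate, so target, in percent of the starting material, stays below the equivalents charged. The second is the level at which target stalls. At 20.0 s, dawn holds 6.2 % and dusk 7.0 %, a gap of 0.8 percentage points against a scatter of 1 point, so the larger charge does not show in the target held that early. Yet from 30.0 s on, dawn averages 8.43 %, although 3.1 equiv were charged.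

I read that stall as a balance: target is made at a steady pace and lost in proportion to c(target) times c(second substrate). If I take that pace to be the same at every charge, an assumption these readings do not test, the stall level times the equivalents is constant at this enzyme loading and this c(starting material). I call this the loss product, 0.261 equiv, and dividing it by a flask's equivalents gives that flask's ceiling.

The two amounts meet at 0.511 equiv. Ochre's charge allows 40.0 % under a ceiling of 65.4 %, while red's allows 60.0 % above a ceiling of 43.6 %. The ceilings then drop to 26.1 %, 17.4 % and 10.5 %. Dusk's opening pace held for 3.0 min would give 67.2 %, more than the 51.1 % at the crossing, so I commit to a row that rises, then falls. As second substrate is used, the ceilings lift, so I expect the falling side to read above them.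

The forecast gives 38 %, 41 %, 28 %, 19.5 % and 12 %, shape rises, then falls, on the ground that “the second substrate kills the enzyme”. Its numbers are its own, not my ceilings.

The flasks give 30.1 %, 36.7 %, 34.9 %, 24.2 % and 11.9 %, shape rises, then falls.

    second substrate + loaded enzyme ⇌ second complex (K = 310 /M, k = 23000 /M/s)
    first complex → loaded enzyme + first product (k = 76.0 /s)
    second complex → free enzyme + target (k = 94.0 /s)
    starting material + free enzyme ⇌ first complex (K = 46.0 /M, k = 6.40 × 10⁵ /M/s)
    second substrate + target → over-reaction product (k = 0.890 /M/s)

Red stands highest, and the row turns at 0.74 equiv, above my 0.511 equiv. In ochre, second substrate is down to 0.323 % of its charge, with target at 30.1 %. The loss product over violet's equivalents gives 10.5 % against 11.9 %. Over green's it gives 17.4 % against 24.2 %, with 28.1 % of green's second substrate left at 3.00 min.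

The earlier runs and the new flask are simulated for an exercise; the scatter is artificial.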